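**Retrosynthetic overview**
1. Target 21 ← Swern oxidation of diol acetate 20 ← triol 17, from i-Bu2AlH reduction of bicyclic keto diester 16 (C9 carbinol set by hydride attack over the C2=C3 bridge; C2=C3 from ester dehydrogenation of 14).
2. 14 ← ketol 12 ← key [3+3] annulation of ring A keto diester 5 with enal 10: one pot forms C1–C8 (amine-catalysed Michael addition) and C5–C6 (aldol), giving both quaternary bridgeheads, the C8 centre and the second ring.
3. Enabling feature: the C9 carbonyl carbon sits between the two bridgeheads C1 and C5, so ring A (C1–C2–C3–C4–C5–C9) is a 1,3-bis-nucleophile (C1 further acidified by its carboxyl carbon) matching the 1,3-bis-electrophilic enal (β-carbon = C8, carbonyl carbon = C6).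
4. 5 ← organocatalytic Michael/aldol condensation of ethyl 3-oxopentanoate 1 with ethyl 4-oxobutenoate 2, then hydrogenation; its ester-bearing centre (C2 of the bicycle) steers C1 and is erased later. 10 ← (R)-citronellal 6 by one-carbon homologation and dehydrogenation.
5. Ring order: ring A first (step 1), then ring C1–C9–C5–C6–C7–C8 in the key step.

Key step: step 5

Remark on numbering: all bicyclic compounds carry the target's locants (C1 formyl-bearing bridgehead, C2=C3 alkene, C4, C5 methyl-bearing bridgehead, C6, C7, C8 with the side chain, C9 one-carbon bridge).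
Remark on the chemistry (assumption): from the SMILES the C9 acetate is syn to the saturated C6–C7–C8 bridge and the C8 side chain is equatorial; compounds 1, 2 and 6 are taken as commercial.

**Step 1**
Reactants: 1 ethyl 3-oxopentanoate; 2 ethyl (2E)-4-oxobut-2-enoate
Product: 4 diethyl (1R)-4-methyl-3-oxocyclohex-4-ene-1,2-dicarboxylate (C2 epimerisable), via Michael adduct 3 (not isolated)
Conditions: (S)-2-[bis(3,5-bis(trifluoromethyl)phenyl)(trimethylsilyloxy)methyl]pyrrolidine (10 mol %), PhCO2H (10 mol %), toluene, 0 °C to rt; then TsOH·H2O (20 mol %), 80 °C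
Reagents that add atoms: none
Why: Iminium-activated Michael addition of the β-keto ester to the enal followed by acid-mediated intramolecular aldol condensation (organocatalytic Robinson-type annulation) is an established route to 5-substituted 6-alkoxycarbonylcyclohex-2-enones, and the silyloxydiarylmethyl group of the catalyst shields one face of the E-iminium ion so that the ester-bearing C1 of 4 is set as R.

**Step 2**
Reactants: 4 diethyl (1R)-4-methyl-3-oxocyclohex-4-ene-1,2-dicarboxylate
Product: 5 diethyl (1R)-4-methyl-3-oxocyclohexane-1,2-dicarboxylate (mixture at C2 and C4)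
Conditions: H2 (1 atm), 10% Pd/C, EtOAc, rt
Reagents that add atoms: none
Why: Heterogeneous catalytic hydrogenation saturates the conjugated enone alkene chemoselectively, and the new C4 centre needs no control because it becomes an enolate carbon in step 5.

**Step 3**
Reactants: 6 (R)-citronellal [(3R)-3,7-dimethyloct-6-enal]
Product: 8 (4R)-4,8-dimethylnon-7-enal, via enol ether 7 (not isolated)
Conditions: Ph3P(Cl)CH2OMe, KN(SiMe3)2, THF, 0 °C; then 2 M HCl, THF, rt
Reagents that add atoms: (methoxymethyl)triphenylphosphonium chloride, COC[P+](c1ccccc1)(c1ccccc1)c1ccccc1.[Cl-]; water, O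
Why: Wittig methoxymethylenation followed by acid hydrolysis of the enol ether is the standard one-carbon homologation of an aldehyde and does not touch the existing stereocentre.

**Step 4**
Reactants: 8 (4R)-4,8-dimethylnon-7-enal
Product: 10 (2E,4R)-4,8-dimethylnona-2,7-dienal, via alpha-phenylselanyl aldehyde 9 (not isolated)
Conditions: N-(phenylseleno)phthalimide, (S)-pyrrolidine-2-carboxamide (5 mol %), CH2Cl2, rt; then NaIO4, NaHCO3, MeOH–H2O, rt
Reagents that add atoms: none
Why: Enamine-catalysed α-selenenylation of the aldehyde followed by periodate oxidation and selenoxide syn-elimination is a standard aldehyde-to-E-enal dehydrogenation that leaves the γ-stereocentre and the trisubstituted alkene alone.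

**Step 5**
Reactants: 5 diethyl (1R)-4-methyl-3-oxocyclohexane-1,2-dicarboxylate; 10 (2E,4R)-4,8-dimethylnona-2,7-dienal
Product: 12 diethyl (1R,2R,5S,8S)-6-hydroxy-5-methyl-8-[(2R)-6-methylhept-5-en-2-yl]-9-oxobicyclo[3.3.1]nonane-1,2-dicarboxylate (both C6 epimers), via keto aldehyde 11 (not isolated)
Conditions: 5 (1.2 equiv), (S)-2-[bis(3,5-bis(trifluoromethyl)phenyl)(trimethylsilyloxy)methyl]pyrrolidine (20 mol %), PhCO2H (20 mol %), toluene, 0 °C to rt; then 1,8-diazabicyclo[5.4.0]undec-7-ene (DBU, 1 equiv), 0 °C to rt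
Reagents that add atoms: none
Why: The amine converts 10 into an E-iminium ion, the enol of 5 adds through its only doubly activated carbon (the future C1) to the β-carbon C8 and hydrolysis releases keto aldehyde 11, after which DBU forms the only ketone enolate still possible (C5, since C1 is now quaternary) and this adds to the C6 aldehyde to give 12. The closest known reaction types are the diarylprolinol-silyl-ether-catalysed Michael addition of cyclic β-keto esters to enals and the base-mediated Michael–aldol α,α'-annulation of 2-oxocycloalkanecarboxylates with enals to bridged bicyclic ketols. The ring closed is the six-membered ring C1–C9–C5–C6–C7–C8, by a 6-(enolexo)-exo-trig aldol addition, whereas the C1–C8 bond is formed intermolecularly. C8 (S) is set by the catalyst, whose bulky silyloxydiarylmethyl group blocks one face of the iminium ion, C1 (R) is set by the neighbouring ester of 5, which sends the electrophile to the opposite ring face, C5 follows from the need for a cis-diaxial three-carbon bridge, and the C6 carbinol is uncontrolled and removed in steps 6 and 7. The step needs C1 rather than C5 to react first (secured by the β-dicarbonyl acidity of C1) and closure from C5 rather than from the ester α-carbon C2 (secured because the ketone α-hydrogen is far more acidic and C2 could only form a five-membered ring). A non-nucleophilic amidine base in an aprotic solvent is chosen so that the non-enolisable C9 ketone of 12 is not opened by retro-Claisen attack of an alkoxide.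

**Step 6**
Reactants: 12 diethyl (1R,2R,5S,8S)-6-hydroxy-5-methyl-8-[(2R)-6-methylhept-5-en-2-yl]-9-oxobicyclo[3.3.1]nonane-1,2-dicarboxylate
Product: 13 diethyl (1R,2R,5S,8S)-5-methyl-8-[(2R)-6-methylhept-5-en-2-yl]-9-oxo-6-(phenoxycarbonothioyloxy)bicyclo[3.3.1]nonane-1,2-dicarboxylate (both C6 epimers)
Conditions: PhOC(S)Cl, pyridine, 4-(dimethylamino)pyridine (cat.), CH2Cl2, rt
Reagents that add atoms: O-phenyl chlorothionoformate, S=C(Cl)Oc1ccccc1
Why: Thioacylation of the secondary C6 alcohol under nucleophilic catalysis gives the radical precursor for a Barton–McCombie deoxygenation under conditions too mild for retro-aldol cleavage, and no stereocentre is formed.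

**Step 7**
Reactants: 13 diethyl (1R,2R,5S,8S)-5-methyl-8-[(2R)-6-methylhept-5-en-2-yl]-9-oxo-6-(phenoxycarbonothioyloxy)bicyclo[3.3.1]nonane-1,2-dicarboxylate
Product: 14 diethyl (1R,2R,5R,8S)-5-methyl-8-[(2R)-6-methylhept-5-en-2-yl]-9-oxobicyclo[3.3.1]nonane-1,2-dicarboxylate
Conditions: Bu3SnH, 2,2'-azobis(2-methylpropionitrile) (cat.), toluene, 100 °C
Reagents that add atoms: none
Why: Barton–McCombie deoxygenation, in which the stannyl radical adds to the thiocarbonyl sulfur, β-scission gives the secondary C6 radical and hydrogen transfer from the stannane gives the methylene group, the side-chain alkene being too remote to cyclise.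

**Step 8**
Reactants: 14 diethyl (1R,2R,5R,8S)-5-methyl-8-[(2R)-6-methylhept-5-en-2-yl]-9-oxobicyclo[3.3.1]nonane-1,2-dicarboxylate
Product: 16 diethyl (1R,5R,8S)-5-methyl-8-[(2R)-6-methylhept-5-en-2-yl]-9-oxobicyclo[3.3.1]non-2-ene-1,2-dicarboxylate, via C2 selenide 15 (not isolated)
Conditions: LiN(i-Pr)2, THF, −78 °C; PhSeBr; then NaIO4, NaHCO3, THF–H2O, rt
Reagents that add atoms: none
Why: The ester α-hydrogen at C2 is the only acidic C–H left (C1 and C5 are quaternary), so enolate selenenylation and selenoxide syn-elimination, which can only run toward C3, install the C2=C3 enoate and erase the auxiliary C2 stereocentre.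

**Step 9**
Reactants: 16 diethyl (1R,5R,8S)-5-methyl-8-[(2R)-6-methylhept-5-en-2-yl]-9-oxobicyclo[3.3.1]non-2-ene-1,2-dicarboxylate
Product: 17 (1S,5R,8S,9R)-1,2-bis(hydroxymethyl)-5-methyl-8-[(2R)-6-methylhept-5-en-2-yl]bicyclo[3.3.1]non-2-en-9-ol
Conditions: i-Bu2AlH (excess), CH2Cl2, −78 to 0 °C; aq. KNaC4H4O6 work-up
Reagents that add atoms: none
Why: Hydride reduction converts both esters into primary alcohols (1,2-reduction of the enoate) and reduces the C9 ketone by steric approach control from the face over the flattened C2=C3–C4 bridge (one pseudo-axial hydrogen there against axial hydrogens on C6 and C8 on the other face), so the C9 hydroxyl ends up syn to the saturated bridge as in the target.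

**Step 10**
Reactants: 17 (1S,5R,8S,9R)-1,2-bis(hydroxymethyl)-5-methyl-8-[(2R)-6-methylhept-5-en-2-yl]bicyclo[3.3.1]non-2-en-9-ol
Product: 18 (1S,5R,8S,9R)-1,2-bis[(tert-butyldimethylsilyloxy)methyl]-5-methyl-8-[(2R)-6-methylhept-5-en-2-yl]bicyclo[3.3.1]non-2-en-9-ol
Conditions: t-BuMe2SiCl (2.2 equiv), imidazole, DMF, 0 °C to rt
Reagents that add atoms: tert-butyldimethylsilyl chloride, CC(C)(C)[Si](C)(C)Cl
Why: Chemoselective silylation, since the two primary hydroxyls react with the bulky silyl chloride whereas the C9 hydroxyl, flanked by two quaternary bridgeheads, does not.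

**Step 11**
Reactants: 18 (1S,5R,8S,9R)-1,2-bis[(tert-butyldimethylsilyloxy)methyl]-5-methyl-8-[(2R)-6-methylhept-5-en-2-yl]bicyclo[3.3.1]non-2-en-9-ol
Product: 19 (1S,5R,8S,9R)-1,2-bis[(tert-butyldimethylsilyloxy)methyl]-5-methyl-8-[(2R)-6-methylhept-5-en-2-yl]bicyclo[3.3.1]non-2-en-9-yl acetate
Conditions: Ac2O, Et3N, 4-(dimethylamino)pyridine, CH2Cl2, 40 °C
Reagents that add atoms: acetic anhydride, CC(=O)OC(C)=O
Why: Acylation under nucleophilic catalysis (N-acetylpyridinium ion) acetylates the hindered secondary C9 alcohol with retention of its configuration.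

**Step 12**
Reactants: 19 (1S,5R,8S,9R)-1,2-bis[(tert-butyldimethylsilyloxy)methyl]-5-methyl-8-[(2R)-6-methylhept-5-en-2-yl]bicyclo[3.3.1]non-2-en-9-yl acetate
Product: 20 (1S,5R,8S,9R)-1,2-bis(hydroxymethyl)-5-methyl-8-[(2R)-6-methylhept-5-en-2-yl]bicyclo[3.3.1]non-2-en-9-yl acetate
Conditions: HF·pyridine, THF–pyridine, 0 °C to rt
Reagents that add atoms: none
Why: Fluoride-mediated desilylation under buffered, mildly acidic conditions cleaves both primary silyl ethers without the base-induced 1,3-acetyl migration from O9 to the hydroxymethyl group on C1.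

**Step 13**
Reactants: 20 (1S,5R,8S,9R)-1,2-bis(hydroxymethyl)-5-methyl-8-[(2R)-6-methylhept-5-en-2-yl]bicyclo[3.3.1]non-2-en-9-yl acetate
Product: 21 (1R,5R,8S,9R)-1,2-diformyl-5-methyl-8-[(2R)-6-methylhept-5-en-2-yl]bicyclo[3.3.1]non-2-en-9-yl acetate (target)
Conditions: (COCl)2, DMSO, CH2Cl2, −78 °C; Et3N, −78 to 0 °C
Reagents that add atoms: none
Why: Swern oxidation activates both primary alcohols as alkoxysulfonium ions before base is added, so the 1,4-diol goes to the 1,4-dialdehyde without lactol or lactone formation, and neither aldehyde can epimerise or eliminate because C1 is quaternary and C2 is sp2.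

**Compound list**
1 | ethyl 3-oxopentanoate | CCC(=O)CC(=O)OCC | starting material
2 | ethyl (2E)-4-oxobut-2-enoate | O=C/C=C/C(=O)OCC | starting material
3 | diethyl (2R)-2-(2-oxoethyl)-3-propanoylbutanedioate (C3 epimers) | O=CC[C@@H](C(=O)OCC)C(C(=O)OCC)C(=O)CC | intermediate (not isolated)
4 | diethyl (1R)-4-methyl-3-oxocyclohex-4-ene-1,2-dicarboxylate (C2 epimerisable) | O=C1C(C)=CC[C@@H](C(=O)OCC)C1C(=O)OCC | intermediate
5 | diethyl (1R)-4-methyl-3-oxocyclohexane-1,2-dicarboxylate (mixture at C2 and C4) | O=C1C(C)CC[C@@H](C(=O)OCC)C1C(=O)OCC | intermediate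
6 | (R)-citronellal, (3R)-3,7-dimethyloct-6-enal | C[C@H](CCC=C(C)C)CC=O | starting material
7 | (4R)-1-methoxy-4,8-dimethylnona-1,7-diene (E/Z mixture) | C[C@H](CCC=C(C)C)CC=COC | intermediate (not isolated)
8 | (4R)-4,8-dimethylnon-7-enal | C[C@H](CCC=C(C)C)CCC=O | intermediate
9 | (4R)-4,8-dimethyl-2-(phenylselanyl)non-7-enal (C2 epimers) | C[C@H](CCC=C(C)C)CC([Se]c1ccccc1)C=O | intermediate (not isolated)
10 | (2E,4R)-4,8-dimethylnona-2,7-dienal | C[C@H](CCC=C(C)C)/C=C/C=O | intermediate
11 | diethyl (1R,2R)-2-[(3S,4R)-4,8-dimethyl-1-oxonon-7-en-3-yl]-4-methyl-3-oxocyclohexane-1,2-dicarboxylate (C4 epimers) | O=C1C(C)CC[C@@H](C(=O)OCC)[C@]1(C(=O)OCC)[C@H]([C@H](C)CCC=C(C)C)CC=O | intermediate (not isolated)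
12 | diethyl (1R,2R,5S,8S)-6-hydroxy-5-methyl-8-[(2R)-6-methylhept-5-en-2-yl]-9-oxobicyclo[3.3.1]nonane-1,2-dicarboxylate (both C6 epimers) | O=C1[C@@]2(C)CC[C@@H](C(=O)OCC)[C@]1(C(=O)OCC)[C@H]([C@H](C)CCC=C(C)C)CC2O | intermediate
13 | diethyl (1R,2R,5S,8S)-5-methyl-8-[(2R)-6-methylhept-5-en-2-yl]-9-oxo-6-(phenoxycarbonothioyloxy)bicyclo[3.3.1]nonane-1,2-dicarboxylate (both C6 epimers) | O=C1[C@@]2(C)CC[C@@H](C(=O)OCC)[C@]1(C(=O)OCC)[C@H]([C@H](C)CCC=C(C)C)CC2OC(=S)Oc3ccccc3 | intermediate
14 | diethyl (1R,2R,5R,8S)-5-methyl-8-[(2R)-6-methylhept-5-en-2-yl]-9-oxobicyclo[3.3.1]nonane-1,2-dicarboxylate | O=C1[C@@]2(C)CC[C@@H](C(=O)OCC)[C@]1(C(=O)OCC)[C@H]([C@H](C)CCC=C(C)C)CC2 | intermediate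
15 | diethyl (1R,5R,8S)-5-methyl-8-[(2R)-6-methylhept-5-en-2-yl]-9-oxo-2-(phenylselanyl)bicyclo[3.3.1]nonane-1,2-dicarboxylate (C2 epimers) | O=C1[C@@]2(C)CCC([Se]c3ccccc3)(C(=O)OCC)[C@]1(C(=O)OCC)[C@H]([C@H](C)CCC=C(C)C)CC2 | intermediate (not isolated)
16 | diethyl (1R,5R,8S)-5-methyl-8-[(2R)-6-methylhept-5-en-2-yl]-9-oxobicyclo[3.3.1]non-2-ene-1,2-dicarboxylate | O=C1[C@@]2(C)CC=C(C(=O)OCC)[C@]1(C(=O)OCC)[C@H]([C@H](C)CCC=C(C)C)CC2 | intermediate
17 | (1S,5R,8S,9R)-1,2-bis(hydroxymethyl)-5-methyl-8-[(2R)-6-methylhept-5-en-2-yl]bicyclo[3.3.1]non-2-en-9-ol | O[C@@H]1[C@@]2(C)CC=C(CO)[C@]1(CO)[C@H]([C@H](C)CCC=C(C)C)CC2 | intermediate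
18 | (1S,5R,8S,9R)-1,2-bis[(tert-butyldimethylsilyloxy)methyl]-5-methyl-8-[(2R)-6-methylhept-5-en-2-yl]bicyclo[3.3.1]non-2-en-9-ol | O[C@@H]1[C@@]2(C)CC=C(CO[Si](C)(C)C(C)(C)C)[C@]1(CO[Si](C)(C)C(C)(C)C)[C@H]([C@H](C)CCC=C(C)C)CC2 | intermediate
19 | (1S,5R,8S,9R)-1,2-bis[(tert-butyldimethylsilyloxy)methyl]-5-methyl-8-[(2R)-6-methylhept-5-en-2-yl]bicyclo[3.3.1]non-2-en-9-yl acetate | CC(=O)O[C@@H]1[C@@]2(C)CC=C(CO[Si](C)(C)C(C)(C)C)[C@]1(CO[Si](C)(C)C(C)(C)C)[C@H]([C@H](C)CCC=C(C)C)CC2 | intermediate
20 | (1S,5R,8S,9R)-1,2-bis(hydroxymethyl)-5-methyl-8-[(2R)-6-methylhept-5-en-2-yl]bicyclo[3.3.1]non-2-en-9-yl acetate | CC(=O)O[C@@H]1[C@@]2(C)CC=C(CO)[C@]1(CO)[C@H]([C@H](C)CCC=C(C)C)CC2 | intermediate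
21 | (1R,5R,8S,9R)-1,2-diformyl-5-methyl-8-[(2R)-6-methylhept-5-en-2-yl]bicyclo[3.3.1]non-2-en-9-yl acetate (CNP0299929.2) | CC(=O)O[C@@H]1[C@@]2(C)CC=C(C=O)[C@]1(C=O)[C@H]([C@H](C)CCC=C(C)C)CC2 | target

**Step count**
Total steps: 13. Longest linear sequence: 11 steps (steps 1, 2, 5–13; the branch through steps 3 and 4 is equally long).

**Steps most likely to fail**

Step 5 (key annulation). The conjugate addition must create the quaternary C1 next to the tertiary C2 and the branched C8. If that C–C bond formation is slow, the catalyst can divert 10 into its dienamine (epimerisation at the γ-carbon), or retro-Michael cleavage can compete during the aldol stage. The fallback sets out from 5 and 10 and comes back at 14, bypassing steps 6 and 7. Enal 10 would be reduced (NaBH4, CeCl3·7H2O, MeOH, 0 °C) to allylic alcohol (2E,4R)-4,8-dimethylnona-2,7-dien-1-ol F1 and converted (ClCO2Me, pyridine, CH2Cl2) into methyl (2E,4R)-4,8-dimethylnona-2,7-dien-1-yl carbonate F2. Branched-selective iridium-catalysed allylic alkylation of 5 with F2 ([Ir(cod)Cl]2, O,O'-(1,1'-binaphthalene-2,2'-diyl) N,N-bis(1-phenylethyl)phosphoramidite of the sense that gives the 8S centre, LiOt-Bu, THF, rt) would form the C1–C8 bond, again anti to the neighbouring ester, giving diethyl (1R,2R)-2-[(3S,4R)-4,8-dimethylnona-1,7-dien-3-yl]-4-methyl-3-oxocyclohexane-1,2-dicarboxylate F3 without amine activation of the enal. Hydroboration–oxidation of the vinyl group (9-borabicyclo[3.3.1]nonane, THF; NaBO3·4H2O) would give diethyl (1R,2R)-2-[(3S,4R)-1-hydroxy-4,8-dimethylnon-7-en-3-yl]-4-methyl-3-oxocyclohexane-1,2-dicarboxylate F4. Iodination (I2, PPh3, imidazole, CH2Cl2) would give diethyl (1R,2R)-2-[(3S,4R)-1-iodo-4,8-dimethylnon-7-en-3-yl]-4-methyl-3-oxocyclohexane-1,2-dicarboxylate F5. Intramolecular C-alkylation of the ketone enolate (KOt-Bu, THF, 0 °C) would then close the C5–C6 bond and give 14.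

Step 8 (ester dehydrogenation). Deprotonation is unambiguous, but C–Se bond formation at the enolate carbon, which lies next to the quaternary C1, may be too slow, so that the enolate is simply reprotonated on work-up. The fallback sets out from 14 and comes back at 16. The enolate would be trapped on oxygen (LiN(i-Pr)2, Me3SiCl, THF, −78 °C) as silyl ketene acetal ethyl (1R,5R,8S)-2-[ethoxy(trimethylsilyloxy)methylidene]-5-methyl-8-[(2R)-6-methylhept-5-en-2-yl]-9-oxobicyclo[3.3.1]nonane-1-carboxylate F6, and Saegusa–Ito dehydrosilylation (Pd(OAc)2, MeCN, rt) would give 16.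

Step 7 (radical deoxygenation). The radical chain may be unproductive at this hindered position, through fragmentation back to the alcohol or 1,2-acyl migration of the C6 radical toward the C9 carbonyl. The fallback sets out from 12 and comes back at 14. Syn-dehydration of 12 with methyl N-(triethylammoniosulfonyl)carbamate (benzene, 50 °C) can only run toward C7, and each C6 epimer has a syn hydrogen there; it would give diethyl (1R,2R,5S,8R)-5-methyl-8-[(2R)-6-methylhept-5-en-2-yl]-9-oxobicyclo[3.3.1]non-6-ene-1,2-dicarboxylate F7. Diimide reduction (2-nitrobenzenesulfonohydrazide, Et3N, CH2Cl2, rt) would saturate the cis-disubstituted ring alkene in preference to the trisubstituted side-chain alkene and give 14.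

**Further compounds**
F1 | step 5 | (2E,4R)-4,8-dimethylnona-2,7-dien-1-ol | C[C@H](CCC=C(C)C)/C=C/CO
F2 | step 5 | methyl (2E,4R)-4,8-dimethylnona-2,7-dien-1-yl carbonate | C[C@H](CCC=C(C)C)/C=C/COC(=O)OC
F3 | step 5 | diethyl (1R,2R)-2-[(3S,4R)-4,8-dimethylnona-1,7-dien-3-yl]-4-methyl-3-oxocyclohexane-1,2-dicarboxylate (C4 epimers) | O=C1C(C)CC[C@@H](C(=O)OCC)[C@]1(C(=O)OCC)[C@H]([C@H](C)CCC=C(C)C)C=C
F4 | step 5 | diethyl (1R,2R)-2-[(3S,4R)-1-hydroxy-4,8-dimethylnon-7-en-3-yl]-4-methyl-3-oxocyclohexane-1,2-dicarboxylate (C4 epimers) | O=C1C(C)CC[C@@H](C(=O)OCC)[C@]1(C(=O)OCC)[C@H]([C@H](C)CCC=C(C)C)CCO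
F5 | step 5 | diethyl (1R,2R)-2-[(3S,4R)-1-iodo-4,8-dimethylnon-7-en-3-yl]-4-methyl-3-oxocyclohexane-1,2-dicarboxylate (C4 epimers) | O=C1C(C)CC[C@@H](C(=O)OCC)[C@]1(C(=O)OCC)[C@H]([C@H](C)CCC=C(C)C)CCI
F6 | step 8 | ethyl (1R,5R,8S)-2-[ethoxy(trimethylsilyloxy)methylidene]-5-methyl-8-[(2R)-6-methylhept-5-en-2-yl]-9-oxobicyclo[3.3.1]nonane-1-carboxylate | O=C1[C@@]2(C)CCC(=C(OCC)O[Si](C)(C)C)[C@]1(C(=O)OCC)[C@H]([C@H](C)CCC=C(C)C)CC2
F7 | step 7 | diethyl (1R,2R,5S,8R)-5-methyl-8-[(2R)-6-methylhept-5-en-2-yl]-9-oxobicyclo[3.3.1]non-6-ene-1,2-dicarboxylate | O=C1[C@@]2(C)CC[C@@H](C(=O)OCC)[C@]1(C(=O)OCC)[C@H]([C@H](C)CCC=C(C)C)C=C2
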